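(Readings and results were generated by integration for an exercise.)

A rate law first order in partner tempts you to read an apparent order of 1. Here, though, the order is taken at fixed conversion, where a larger charge also changes the fraction left. You must choose which charge to raise in the next run of this flask, partner or free catalyst, and the higher apparent order gets the raise.

| flask | left-handed substrate | right-handed substrate | partner | protic impurity | free catalyst | remark |
|---|---|---|---|---|---|---|
| maple | 1 M | 1 M | 1 M | 0.20 M | 2 mM | the very flask that is asked about, followed so far |
| flask | 1.0 M | 1.0 M | 1.00 M | 0.200 M | 2.0 mM |  |

maple run (percent of the left-handed substrate and right-handed substrate together charged)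

| time / min | left-handed product / % | left-handed substrate / % |
|---|---|---|
| 5.00 | 1.5 | 48.5 |
| 15.0 | 4.0 | 44.6 |
| 25.0 | 7.8 | 42.7 |
| 40.0 | 10.4 | 39.4 |
| 60.0 | 13.1 | 37.0 |

(standard deviation of a reading: 0.5 percentage points)

- free catalyst is single-handed; left-handed substrate and right-handed substrate are mirror images of each other, charged as a racemate, each of them at the stated concentration
- what was read earlier has a scatter of 0.5 percentage points, one standard deviation
- what may be going on: free catalyst + left-handed substrate <-> catalyst intermediate A; free catalyst + right-handed substrate <-> catalyst intermediate B; partner + catalyst intermediate A -> free catalyst + left-handed product; partner + catalyst intermediate B -> free catalyst + right-handed product; 2 partner -> homo dimer; partner + protic impurity -> quenched reagent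
- no earlier run changes the charge of free catalyst; that part of a forecast is a guess
- no earlier run changes the charge of partner; that part of a forecast is a guess

- apparent order in free catalyst when 10% of the left-handed substrate and right-handed substrate together are converted (percent change of the rate of making left-handed product for one percent more free catalyst charged)
- apparent order in partner when 10% of the left-handed substrate and right-handed substrate together are converted (percent change of the rate of making left-handed product for one percent more partner charged)

In the maple run, the readings put the gain of left-handed product per minute up to 25.0 min at about 2.31 times the gain from 40.0 min to 60.0 min, yet left-handed substrate was still read at 74.0% of its charge at 60.0 min. So I follow the fraction of partner left. Let c_B, c_H and c_S be the charges of partner, protic impurity and each substrate, and x the conversion asked. I debit partner for the whole impurity charge and for one partner per substrate converted: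

φ = 1 − c_H/c_B − 2·x·c_S/c_B = 60.0%

This φ is the spare fraction of partner at that conversion; it leaves out the homo dimer. In this reckoning the debits are fixed amounts at fixed x, so [partner] = φ·c_B; if the rate follows [partner], the apparent order in partner, n_B, is the logarithmic slope of [partner] against c_B:

n_B = 1/φ = 1.67

For free catalyst I have no such balance and commit to no number.

The forecast gives 1.15 in free catalyst and 1.4 in partner, holding that “The side losses and any partial saturation in partner temper this”; my partner order is higher.

The flask gives 1.5 in free catalyst and 1.8 in partner, above the 1.67 from φ = 60.0% and above the catalyst order, so the next run raises partner.

free catalyst + left-handed substrate ⇌ catalyst intermediate A (K = 5.00 /M, k = 28.0 /M/s); free catalyst + right-handed substrate ⇌ catalyst intermediate B (K = 0.790 /M, k = 1.30 /M/s); partner + catalyst intermediate A → free catalyst + left-handed product (k = 0.100 /M/s); partner + catalyst intermediate B → free catalyst + right-handed product (k = 0.00170 /M/s); 2 partner → homo dimer (k = 1.10 × 10⁻⁴ /M/s); partner + protic impurity → quenched reagent (k = 0.00180 /M/s) At 0.911 h, partner's half-life by the step making left-handed product is 1.4 h, shorter than the 13 h by the loss to quenched reagent, and at 12.0 h partner, the limiting reagent, stands at 0.16% of its charge with 50% of the left-handed substrate left.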